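(All constants were chosen freely; what happens was integrated by code.)

Begin with the flask.

    substrate + reagent + catalyst → catalyst + target (k1 = 4.90 × 10⁵ M⁻² min⁻¹)
    gas ⇌ reagent, rate k2*(csat - [reagent]) (k2 = 35.5 min⁻¹, csat = 2.1 mM)
    2 catalyst ⇌ resting dimer, settled at all times (K3 = 30200 M⁻¹)

substrate 49 mM; gas 2.1 mM (held); catalyst 0.24 mM

- for a step with 2 of a species take k times the square, and two of it per event
- at the start none of reagent is dissolved
- a form made of two catalysts counts as two
- charge of substrate (flask): 49 mM

* the form that holds most of the catalyst when 20% of the substrate are converted (resting dimer / catalyst)
* its share of the catalyst then
* factor on the rate of making target when 20% of the substrate are converted if catalyst is charged twice over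
* factor on the rate when 20% of the substrate are converted if catalyst is charged at 0.025 mM instead

I reckoned on the catalyst that was not paired. Free catalyst plus twice the resting dimer had to make up the charge, and the dimer had to stand at 30200 M⁻¹ times the square of the free catalyst. Solving that balance gave 0.0553 mM of free catalyst, the unpaired part of a charge at balance. That was 23.0% of the catalyst, so I put 77.0% in the resting dimer, the resting state here.

For twice the charge I first bracketed the factor with reagent at saturation. A catalyst wholly free gave 2 as the upper bound, and one wholly dimer gave 1.41 as the lower. The balance at twice the charge left 0.0813 mM free, which tightened the factor to 1.47.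

I reckoned that reaction drew on dissolved reagent at 1.06 min⁻¹ at 20% conversion, against a transfer of 35.5 min⁻¹, so I put reagent at 97.1% of saturation, and at 95.8% with twice the charge. My figure came down to 1.45.

The forecast named the resting dimer at 77%, with factors 1.45 and 0.253, expecting “close to square-root behaviour at high loading and closer to first order on dilution”; its doubling factor lay inside my bracket.

The run reached 20% conversion after 0.0680 h, making target at 130 mM h⁻¹, with the resting dimer holding 77.0% of the catalyst, and twice the charge multiplied that rate by 1.45. For the flask charged at 0.025 mM, the same balance gave me 0.0137 mM free, which is 54.8% of that charge. With reagent at 99.3% of saturation, I reckoned a factor of 0.253 on the rate. The run on that flask gave 0.253.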